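**Plan**

- Retrosynthesis: the 5-OH is traced back to a 5-OMe and the C3–OH bond is cut, which leads to hexamethoxyflavone 14. In 14 the bonds C4a–C4, C4–C3 and O1–C2 of ring C are cut, giving iodophenol 8, carbon monoxide 11 and arylalkyne 10.
- Enabling feature: the C4 carbonyl of ring C lies between C4a of ring A and the C3=C2–aryl unit, and O1 sits on the ring-A carbon next to C4a. C4 can therefore be carbon monoxide inserted between an o-iodophenol carbon and a terminal alkyne carbon.
- Forward, ring A piece: salicylaldehyde 1 is MOM-protected, oxidised (Baeyer–Villiger), O-methylated, lithiated and iodinated next to the OMOM group, and deprotected to 8 (five steps). Ring B piece: aldehyde 9 is homologated to alkyne 10 (one step).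
- Ring C, the only ring formed, closes in step 7. C3 is then hydroxylated through the 2,3-epoxide, and the chelated 5-OMe is cleaved with BCl3.
- Stereochemistry: the target is achiral. The only stereogenic intermediate, epoxide 15, is racemic, and its stereocentres are destroyed in the step that forms it.

Key step: step 7

**Route**

Step 1
Reactants: 1 2-hydroxy-4,6-dimethoxybenzaldehyde
Product: 2 2,4-dimethoxy-6-(methoxymethoxy)benzaldehyde
Conditions: MOMCl, K2CO3, DMF, 0 °C → rt
Reagents that add atoms: chloromethyl methyl ether, COCCl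
Why: Williamson-type O-alkylation of the acidic salicylaldehyde phenoxide gives the MOM ether, which later serves as the directing group for lithiation.

Step 2
Reactants: 2 2,4-dimethoxy-6-(methoxymethoxy)benzaldehyde
Product: 4 2,4-dimethoxy-6-(methoxymethoxy)phenol, via aryl formate 3 (not isolated)
Conditions: mCPBA, CH2Cl2, 0 °C → rt; aq. NaHCO3 wash; then K2CO3 (cat.), MeOH, rt, under argon
Reagents that add atoms: 3-chloroperoxybenzoic acid, OOC(=O)c1cccc(Cl)c1
Why: Baeyer–Villiger (Dakin-type) oxidation, in which the electron-rich trialkoxyaryl group migrates in the Criegee intermediate to give the formate, and mild methanolysis then frees the phenol without touching the MOM acetal.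

Step 3
Reactants: 4 2,4-dimethoxy-6-(methoxymethoxy)phenol
Product: 5 1,2,5-trimethoxy-3-(methoxymethoxy)benzene
Conditions: MeI, K2CO3, acetone, reflux
Reagents that add atoms: iodomethane, CI
Why: Williamson O-methylation of the phenoxide, carried out promptly because the electron-rich phenol 4 is prone to air oxidation.

Step 4
Reactants: 5 1,2,5-trimethoxy-3-(methoxymethoxy)benzene
Product: 7 2-iodo-1,4,5-trimethoxy-3-(methoxymethoxy)benzene, via aryllithium 6 (not isolated)
Conditions: n-BuLi, THF, 0 °C; then I2, THF, −78 °C → rt
Reagents that add atoms: iodine, II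
Why: Directed ortho-metalation, in which the chelating OMOM group holds n-BuLi at the only hydrogen ortho to it, a hydrogen further acidified by the flanking methoxy group, so deprotonation should occur there rather than between the two methoxy groups, and iodine then traps the aryllithium.

Step 5
Reactants: 7 2-iodo-1,4,5-trimethoxy-3-(methoxymethoxy)benzene
Product: 8 2-iodo-3,5,6-trimethoxyphenol
Conditions: HCl (1.25 M in MeOH), rt
Reagents that add atoms: none
Why: Acid-catalysed acetal exchange removes the MOM group, and dilute anhydrous acid at room temperature is chosen so that the methyl ethers stay intact and the electron-rich ring is not protodeiodinated.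

Step 6
Reactants: 9 3,4,5-trimethoxybenzaldehyde
Product: 10 5-ethynyl-1,2,3-trimethoxybenzene
Conditions: dimethyl (1-diazo-2-oxopropyl)phosphonate, K2CO3, MeOH, rt
Reagents that add atoms: dimethyl (1-diazo-2-oxopropyl)phosphonate, COP(=O)(OC)C(=[N+]=[N-])C(C)=O
Why: Ohira–Bestmann (Seyferth–Gilbert) homologation, in which the diazomethylphosphonate anion generated by methanolysis adds to the non-enolisable aldehyde, phosphate is eliminated, and loss of nitrogen with 1,2-hydrogen shift of the alkylidene carbene gives the terminal alkyne.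

Step 7
Reactants: 8 2-iodo-3,5,6-trimethoxyphenol; 10 5-ethynyl-1,2,3-trimethoxybenzene; 11 carbon monoxide
Product: 14 5,7,8-trimethoxy-2-(3,4,5-trimethoxyphenyl)-4H-chromen-4-one, via hydroxyaryl ynone 12 (not isolated), via diethylamino enone 13 (not isolated)
Conditions: PdCl2(dppf) (3 mol %), CO (20 bar), Et2NH (solvent and base), 120 °C, autoclave; 10 in slight excess
Reagents that add atoms: none
Why: PdCl2(dppf) is reduced in situ to zerovalent palladium, which inserts into the C–I bond of 8; CO insertion gives a divalent aroylpalladium iodide, and transfer of the acetylide of 10 (deprotonated by Et2NH) followed by reductive elimination forms the C4a–C4 and C4–C3 bonds of ynone 12. Et2NH then adds to C2 of 12 to give enaminone 13, and the neighbouring phenol oxygen attacks the same carbon and expels the amine, forming the O1–C2 bond. The closest known reaction type is the palladium-catalysed carbonylative Sonogashira coupling–annulation of o-iodophenols with terminal alkynes to flavones and chromones. The single ring formed, pyranone ring C, closes in a 6-endo mode (6-endo-dig with respect to the ynone, realised as a 6-endo-trig addition–elimination on 13), and no stereocentre is created. The step needs CO insertion to precede alkyne coupling, which the CO pressure should secure against direct alkynylation and benzofuran formation, and it needs 6-endo closure to beat 5-exo closure to the aurone, which the secondary-amine pathway through 13 and the absence of strong base should secure. The ring-A pattern is fixed by the substrate, because iodine sits on the carbon between the only free hydroxyl and the methoxy group that becomes 5-OMe, so only the 5,7,8-arrangement can result.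

Step 8
Reactants: 14 5,7,8-trimethoxy-2-(3,4,5-trimethoxyphenyl)-4H-chromen-4-one
Product: 16 3-hydroxy-5,7,8-trimethoxy-2-(3,4,5-trimethoxyphenyl)-4H-chromen-4-one, via flavone epoxide 15 (not isolated)
Conditions: DMDO (excess, in acetone), CH2Cl2, 0 °C → rt; evaporate; then p-TsOH·H2O (cat.), CH2Cl2, rt
Reagents that add atoms: dimethyldioxirane, CC1(C)OO1
Why: Dioxirane epoxidation of the C2=C3 bond followed by acid-catalysed oxirane opening at C2 (cation stabilised by O1 and the aryl group) and loss of H3 is the established flavone-to-flavonol conversion, and it has precedent on fully methylated polymethoxyflavones.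

Step 9
Reactants: 16 3-hydroxy-5,7,8-trimethoxy-2-(3,4,5-trimethoxyphenyl)-4H-chromen-4-one
Product: 17 3,5-dihydroxy-7,8,3',4',5'-pentamethoxyflavone
Conditions: BCl3 (about 3 equiv), CH2Cl2, −78 → 0 °C; then H2O
Reagents that add atoms: none
Why: Chelation-controlled Lewis-acid ether cleavage, in which boron bound to the C4 carbonyl activates only the peri 5-methoxy group toward chloride attack on its methyl, while the methoxy groups that cannot chelate should survive at low temperature.

**Compound list**

1 | 2-hydroxy-4,6-dimethoxybenzaldehyde | COc1cc(O)c(C=O)c(OC)c1 | starting material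
2 | 2,4-dimethoxy-6-(methoxymethoxy)benzaldehyde | COCOc1cc(OC)cc(OC)c1C=O | intermediate
3 | 2,4-dimethoxy-6-(methoxymethoxy)phenyl formate (not isolated) | COCOc1cc(OC)cc(OC)c1OC=O | intermediate
4 | 2,4-dimethoxy-6-(methoxymethoxy)phenol | COCOc1cc(OC)cc(OC)c1O | intermediate
5 | 1,2,5-trimethoxy-3-(methoxymethoxy)benzene | COCOc1cc(OC)cc(OC)c1OC | intermediate
6 | [3,4,6-trimethoxy-2-(methoxymethoxy)phenyl]lithium (not isolated) | COCOc1c([Li])c(OC)cc(OC)c1OC | intermediate
7 | 2-iodo-1,4,5-trimethoxy-3-(methoxymethoxy)benzene | COCOc1c(I)c(OC)cc(OC)c1OC | intermediate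
8 | 2-iodo-3,5,6-trimethoxyphenol | COc1cc(OC)c(I)c(O)c1OC | intermediate
9 | 3,4,5-trimethoxybenzaldehyde | COc1cc(C=O)cc(OC)c1OC | starting material
10 | 5-ethynyl-1,2,3-trimethoxybenzene | C#Cc1cc(OC)c(OC)c(OC)c1 | intermediate
11 | carbon monoxide | [C-]#[O+] | starting material
12 | 1-(2-hydroxy-3,4,6-trimethoxyphenyl)-3-(3,4,5-trimethoxyphenyl)prop-2-yn-1-one (not isolated) | O=C(C#Cc1cc(OC)c(OC)c(OC)c1)c1c(O)c(OC)c(OC)cc1OC | intermediate
13 | (E)-3-(diethylamino)-1-(2-hydroxy-3,4,6-trimethoxyphenyl)-3-(3,4,5-trimethoxyphenyl)prop-2-en-1-one (not isolated; drawn as the E isomer, the geometry has no consequence) | CCN(CC)/C(=C/C(=O)c1c(O)c(OC)c(OC)cc1OC)c1cc(OC)c(OC)c(OC)c1 | intermediate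
14 | 5,7,8-trimethoxy-2-(3,4,5-trimethoxyphenyl)-4H-chromen-4-one | COc1cc(-c2cc(=O)c3c(OC)cc(OC)c(OC)c3o2)cc(OC)c1OC | intermediate
15 | 2,3-epoxy-5,7,8-trimethoxy-2-(3,4,5-trimethoxyphenyl)-2,3-dihydro-4H-chromen-4-one (not isolated; racemic, oxirane cis-fused to the pyranone, one enantiomer drawn) | O=C1[C@H]2O[C@@]2(c2cc(OC)c(OC)c(OC)c2)Oc2c(OC)c(OC)cc(OC)c12 | intermediate
16 | 3-hydroxy-5,7,8-trimethoxy-2-(3,4,5-trimethoxyphenyl)-4H-chromen-4-one | COc1cc(-c2oc3c(OC)c(OC)cc(OC)c3c(=O)c2O)cc(OC)c1OC | intermediate
17 | 3,5-dihydroxy-7,8,3',4',5'-pentamethoxyflavone | COc1cc(-c2oc3c(OC)c(OC)cc(O)c3c(=O)c2O)cc(OC)c1OC | target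

**Step count**

Total step count: 9. Longest linear sequence: 8 steps (steps 1–5, 7, 8, 9).

**Steps most likely to fail**

Step 7. On this hindered, electron-rich iodide, carbonylation may be outrun by direct alkynylation and closure to a 2-arylbenzofuran, by aminocarbonylation of the aroylpalladium species with diethylamine, or by 5-exo closure to the aurone. The fallback sets out from 5 and 10, rejoins the route at ynone 12 and ends at 14; it builds the ynone without palladium, the carbonyl carbon coming from a carbamoyl chloride. Alkyne 10 is deprotonated with n-BuLi in THF at −78 °C to [(3,4,5-trimethoxyphenyl)ethynyl]lithium F1. F1 is acylated with N-methoxy-N-methylcarbamoyl chloride to N-methoxy-N-methyl-3-(3,4,5-trimethoxyphenyl)prop-2-ynamide F2. Aryllithium 6, generated from 5 as in step 4, is added to F2 (THF, −78 → 0 °C) to give 1-[3,4,6-trimethoxy-2-(methoxymethoxy)phenyl]-3-(3,4,5-trimethoxyphenyl)prop-2-yn-1-one F3. Methanolic HCl removes the MOM group to give 12, now isolated, and Et2NH in EtOH at room temperature closes ring C through 13 to 14.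

Step 4. Metalation may be misdirected to the hydrogen between the two methoxy groups, giving an iodide para to the masked hydroxyl that cannot annulate. The fallback sets out from 5 and comes back at 8; it replaces the MOM group by the strongest oxygen-based directing group. Methanolic HCl converts 5 into 2,3,5-trimethoxyphenol F4. NaH and diethylcarbamoyl chloride in THF give 2,3,5-trimethoxyphenyl N,N-diethylcarbamate F5. s-BuLi/TMEDA in THF at −78 °C, kept cold to prevent anionic Fries rearrangement, gives {2-[(diethylcarbamoyl)oxy]-3,4,6-trimethoxyphenyl}lithium F6. Iodine converts F6 into 2-iodo-3,5,6-trimethoxyphenyl N,N-diethylcarbamate F7, and NaOH in aqueous EtOH at reflux releases 8.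

Step 9. The boron may be sequestered by the 3-hydroxy-4-keto chelate, so that the 5-methoxy group is cleaved only under forcing conditions, under which the central 4'-methoxy or the 8-methoxy group may also be lost. The fallback sets out from 16 and comes back at 17; it masks the competing chelating group. Ac2O/pyridine gives 5,7,8-trimethoxy-4-oxo-2-(3,4,5-trimethoxyphenyl)-4H-chromen-3-yl acetate F8. BCl3 in CH2Cl2 (−78 → 0 °C), which can now chelate only between the C4 carbonyl and the 5-methoxy group, gives 5-hydroxy-7,8-dimethoxy-4-oxo-2-(3,4,5-trimethoxyphenyl)-4H-chromen-3-yl acetate F9. K2CO3 in MeOH at room temperature removes the acetate to give 17.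

**Further compounds**

F1 | step 7 | [(3,4,5-trimethoxyphenyl)ethynyl]lithium | [Li]C#Cc1cc(OC)c(OC)c(OC)c1
F2 | step 7 | N-methoxy-N-methyl-3-(3,4,5-trimethoxyphenyl)prop-2-ynamide | CON(C)C(=O)C#Cc1cc(OC)c(OC)c(OC)c1
F3 | step 7 | 1-[3,4,6-trimethoxy-2-(methoxymethoxy)phenyl]-3-(3,4,5-trimethoxyphenyl)prop-2-yn-1-one | COCOc1c(C(=O)C#Cc2cc(OC)c(OC)c(OC)c2)c(OC)cc(OC)c1OC
F4 | step 4 | 2,3,5-trimethoxyphenol | COc1cc(O)c(OC)c(OC)c1
F5 | step 4 | 2,3,5-trimethoxyphenyl N,N-diethylcarbamate | CCN(CC)C(=O)Oc1cc(OC)cc(OC)c1OC
F6 | step 4 | {2-[(diethylcarbamoyl)oxy]-3,4,6-trimethoxyphenyl}lithium | CCN(CC)C(=O)Oc1c([Li])c(OC)cc(OC)c1OC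
F7 | step 4 | 2-iodo-3,5,6-trimethoxyphenyl N,N-diethylcarbamate | CCN(CC)C(=O)Oc1c(I)c(OC)cc(OC)c1OC
F8 | step 9 | 5,7,8-trimethoxy-4-oxo-2-(3,4,5-trimethoxyphenyl)-4H-chromen-3-yl acetate | COc1cc(-c2oc3c(OC)c(OC)cc(OC)c3c(=O)c2OC(C)=O)cc(OC)c1OC
F9 | step 9 | 5-hydroxy-7,8-dimethoxy-4-oxo-2-(3,4,5-trimethoxyphenyl)-4H-chromen-3-yl acetate | COc1cc(-c2oc3c(OC)c(OC)cc(O)c3c(=O)c2OC(C)=O)cc(OC)c1OC
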